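Readings and results come from a simulation from invented constants, noise included.

The slowness of the products set my reckoning. In violet the substrate fell with a first-order constant of about 0.814 min⁻¹, read at 3.00 min. Yet at 5.00 min, with 0.1% of it left, target and side product together stood at 35.2% of the charge, so I took the rest to sit in unseen forms.

- violet: substrate 10 mM; gas 0.83 mM (held); run made earlier
- flask: substrate 5.0 mM; gas 0.83 mM (held); time 25 min

- violet (time / min: target / %, side product / %, substrate / %): 0.833: 2.2, 0, 47.6; 1.50: 7.9, 0.5, 30.4; 2.50: 10.5, 6.5, 12.7; 3.00: 13.9, 9.1, 8.7; 4.00: 17.1, 11.6, 5.3; 5.00: 20.6, 14.6, 0.1

(scatter of a reading: 1 percentage point)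

- at the start none of the gas is in solution

- share of target in target plus side product at 40 s
- share of target in target plus side product at 4.0 min
- share of target in target plus side product at 25 min
- which of target and side product there is more of at 25 min

I built the flask up step by step and counted side product as a correction to target. With the main step by itself, one route to target, the share of target is 100 percent. A side path competing for the same unseen pool brings in the selectivity factor, side product per target, which I read in violet as 0.678 at 4.00 min. If dissolved gas stood at saturation in both flasks, that factor carried over and the flask's share was 59.6%.

Then I added the slow supply of gas, suggested by violet's lag: 0.5% of side product against 7.9% of target at 1.50 min. I supposed the gas level to sink as the charge rises. As a second case I took the level, and the factor with it, inverse to the charge: half the charge then multiplied the factor by 2.00, for a share of 42.4%. I took the geometric mean of these two cases, 0.959, and called it the charge-scaled selectivity: violet's factor times the root of violet's charge over the new charge. That gave a share of 51.0% at 4.0 min. The same root on violet's last reading gave 1.00 at 5.00 min, about level. Violet's factor read higher there than the 0.619 at 2.50 min, so I expected side product ahead at 25 min, a close call with a scatter of 1 percentage point on each reading.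

The forecast gave 97% at 40 s, 52% at 4.0 min and 47% at 25 min, with side product ahead; it allowed that gas supply may partly limit side product, and went on: “If so, halving the charge favours side product”. My figure at 4.0 min was 51.0%, and I reckoned none at 40 s.

The flask gave 66.3% at 40 s, 53.0% at 4.0 min and 45.2% at 25 min, with side product ahead, 31.0% against 25.6%. The forecast stood 31 points high at 40 s. In the flask, target and side product stood level at 5.34 min, at 20.5% each. The flask's share at 4.0 min means 0.887 of side product per target, against the 0.959 I carried over.

    substrate → intermediate B (k = 0.0140 s⁻¹)
    gas ⇌ coupling partner, rate k2*(csat - [coupling partner]) (kL = 0.120 s⁻¹)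
    intermediate C → target (k = 0.0360 s⁻¹)
    coupling partner + intermediate B → intermediate C (k = 15.0 M⁻¹ s⁻¹)
    target ⇌ isomer of the product (K = 1.70, k = 0.0210 s⁻¹)
    substrate + coupling partner ⇌ intermediate A (K = 130 M⁻¹, k = 190 M⁻¹ s⁻¹)
    coupling partner + intermediate C → side product (k = 23.0 M⁻¹ s⁻¹)
    coupling partner + intermediate C ⇌ intermediate D (K = 5500 M⁻¹, k = 65.0 M⁻¹ s⁻¹)

On the neighbouring flask with 20 mM of substrate, the same root on violet's factor gives 0.480, a share of 67.6% at 4.0 min. The computed share in that flask is 68.8%.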